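**Retrosynthetic overview**
1. Target ⇒ gem-diprenylation at C3 after base opening of a C2–O–C7' bridge ⇒ C5-isobutyryl bridged enol ether ⇒ C-acylation of the unacylated bridged enol ether.
2. Bridged enol ether ⇒ intramolecular Markovnikov hydroalkoxylation of C7'=C8' by the axial ring A enol (fixes C7' and the spiro carbon) ⇒ spiro trione with two equivalent ring A arms.
3. Spiro trione ⇒ intramolecular Diels–Alder reaction of the ring-opened (oxatriene) form of a 2H-chromene: exocyclic diene C1=C8'–C7'=C6' plus vinyl C1'=C2'; cyclopentane and spirocyclohexene form together (sets C2', C6').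
4. 2H-Chromene ⇒ Knoevenagel/oxa-6π electrocyclization of phloroglucinol with (E)-8-oxolinalool ⇒ (R)-linalool, which supplies C3' and all ten terpenoid carbons.
5. Ring order: pyran (temporary) → cyclopentane + spirocyclohexene (one step) → bridging oxolane (temporary) → ring A substituents last.

Labels and assumption: ring A carbons are C1 (spiro) to C6; terpenoid carbons C1'–C10' keep linalool numbering (C8' = former aldehyde carbon, C9'/C10' = methyls on C7'/C3'). Prenyl bromide, isobutyric acid and the other reagents are taken as commercial. The route has not been run; yields and selectivities are expectations.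

Step 1
Reactants: 1 (R)-(−)-linalool
Product: 3 (E)-8-oxolinalool, via (E)-8-hydroxylinalool 2 (not isolated)
Conditions: SeO2 (1.2 equiv), 1,4-dioxane/EtOH 9:1, 80 °C
Reagents that add atoms: selenium dioxide O=[Se]=O
Why: Riley allylic oxidation (ene reaction then [2,3]-sigmatropic shift) attacks the (E)-methyl of the trisubstituted alkene to give allylic alcohol 2, which SeO2 takes on to the (E)-enal, while the vinyl carbinol with its bought (R) centre is untouched.

Step 2
Reactants: 3 (E)-8-oxolinalool; 4 phloroglucinol (3 equiv)
Product: 6 2-[(3R)-3-hydroxy-3-methylpent-4-enyl]-3-methyl-2H-chromene-5,7-diol, via oxatriene 5 (not isolated)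
Conditions: ethylenediammonium diacetate (20 mol %), MeOH, 65 °C
Reagents that add atoms: none
Why: Knoevenagel-type condensation at a ring CH gives oxatriene 5, which closes by oxa-6π electrocyclization to the aromatic chromene; excess phloroglucinol suppresses double condensation, and the new C2 centre forms as both epimers, which is harmless because step 3 erases it.

Step 3
Reactants: 6 2H-chromene
Product: 7 trans-fused spiro-hexahydroindene trione (Diels–Alder adduct)
Conditions: pyridine (0.01 M, degassed), sealed tube, 190 °C
Reagents that add atoms: none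
Why: In hot pyridine chromene 6 reopens by retro-oxa-6π electrocyclization to oxatriene 5 (the species already passed through in step 2, now free of excess phloroglucinol, which could otherwise trap it), whose exocyclic diene adds the tethered vinyl group in an intramolecular Diels–Alder reaction; the anti (tether-exo) transition state is expected to give the trans ring fusion (C6'), and the C3' carbinol, with OH rather than CH3 turned toward the incoming ring A carbonyl (hydrogen bond), is expected to set C2' with C1' cis to OH, while C1 is not yet stereogenic because the two ring A arms are equivalent by tautomerism.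

Step 4
Reactants: 7 spiro trione
Product: 8 C2–O–C7' bridged enol ether
Conditions: Co(salen) [N,N'-bis(3,5-di-tert-butylsalicylidene)ethane-1,2-diaminatocobalt, achiral, divalent cobalt] (5 mol %), N-fluoro-2,4,6-trimethylpyridinium tetrafluoroborate (1.2 equiv), PhSiH3 (1.2 equiv), PhCF3, rt
Reagents that add atoms: none
Why: Cobalt hydride hydrogen-atom transfer to C8' and oxidation of the tertiary C7' radical (radical–polar crossover hydroalkoxylation of Mukaiyama type) give a cation that only the axial ring A enol oxygen can reach on the locked chair, so the 6-oxabicyclo[3.2.1] closure sets C7' (O axial, cis to H2') and makes C1 stereogenic with the bridged carbon C2 axial; the 3'-OH is trans to C7' and cannot compete.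

Step 5
Reactants: 8 bridged enol ether
Product: 10 5-isobutyryl bridged enol ether, via enol isobutyrate 9 (not isolated)
Conditions: iPrCO2H (1.2 equiv), DCC (1.2 equiv), DMAP (0.3 equiv), CH2Cl2, 0 °C to rt
Reagents that add atoms: isobutyric acid CC(C)C(=O)O
Why: Steglich-type O-acylation of the only free enol (the C6/C4 vinylogous acid) and DMAP-mediated 1,3 O-to-C acyl migration place the isobutyryl group on C5, the carbon between the two unbridged oxygens; the hindered tertiary 3'-OH does not react and no stereocentre is touched.

Step 6
Reactants: 10 5-isobutyryl bridged enol ether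
Product: 13 target, via hydroxy triketone 11 (not isolated), via mono-prenyl triketone 12 (not isolated)
Conditions: KOH (2 M aq)/1,4-dioxane, 50 °C; then 0 °C, prenyl bromide (2.5 equiv); cold dilute HCl work-up
Reagents that add atoms: potassium hydroxide (aqueous) [K+].[OH-]; prenyl bromide CC(C)=CCBr
Why: Hydroxide adds to C2 of the vinylogous ester and expels the C7' alkoxide (addition–elimination; the C7'–O bond is not broken, so its configuration is kept), and the triketone polyanion is then C-alkylated twice at C3, the only ring CH2 left (lupulone-type gem-diprenylation through 12), which makes the formerly bridged axial carbonyl the one next to the gem-diprenyl carbon, as in the target.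

**Compound list**
1 | (R)-(−)-linalool, (3R)-3,7-dimethylocta-1,6-dien-3-ol | C=C[C@](C)(O)CCC=C(C)C | starting material
2 | (E)-8-hydroxylinalool, (2E,6R)-2,6-dimethylocta-2,7-diene-1,6-diol | C=C[C@](C)(O)CC/C=C(\C)CO | intermediate
3 | (E)-8-oxolinalool, (2E,6R)-6-hydroxy-2,6-dimethylocta-2,7-dienal | C=C[C@](C)(O)CC/C=C(\C)C=O | intermediate
4 | phloroglucinol (benzene-1,3,5-triol) | Oc1cc(O)cc(O)c1 | starting material
5 | oxatriene (ring-opened o-quinone methide form of 6): 5-hydroxy-2-[(2E,6R)-6-hydroxy-2,6-dimethylocta-2,7-dienylidene]cyclohex-4-ene-1,3-dione | C=C[C@](C)(O)CC/C=C(\C)C=C1C(=O)CC(O)=CC1=O | intermediate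
6 | 2-[(3R)-3-hydroxy-3-methylpent-4-enyl]-3-methyl-2H-chromene-5,7-diol (both C2 epimers) | C=C[C@](C)(O)CCC1Oc2cc(O)cc(O)c2C=C1C | intermediate
7 | spiro trione: ring A is a 2,2-disubstituted 5-hydroxycyclohex-4-ene-1,3-dione whose quaternary carbon is the spiro carbon C1; six-ring C1–C1'H2–C2'H–C6'H–C7'(CH3)=C8'H is trans-fused at C2'–C6' to the cyclopentane C2'–C3'(CH3)(OH)–C4'H2–C5'H2–C6'; 3'R, 3'-OH cis to C1'; C1 not stereogenic | O=C1CC(O)=CC(=O)C12C[C@H]3[C@@H](CC[C@@]3(C)O)C(C)=C2 | intermediate
8 | bridged enol ether: ring A is C2(O–)=C3H–C4(=O)–C5H=C6(OH); the C2 oxygen is bonded to C7' (oxolane C1/C8'/C7'/O/C2); C7'–O axial and cis to H2', 7'-CH3 equatorial; rest as in 7 | OC1=CC(=O)C=C2O[C@@]3(C)C[C@@]12C[C@H]4[C@H]3CC[C@@]4(C)O | intermediate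
9 | enol isobutyrate of 8 (O-acylated at the C6 enol oxygen) | CC(C)C(=O)OC1=CC(=O)C=C2O[C@@]3(C)C[C@@]12C[C@H]4[C@H]3CC[C@@]4(C)O | intermediate
10 | 5-isobutyryl derivative of 8 (C6(OH)=C5(COiPr)–C4=O, bridge intact) | OC1=C(C(=O)C(C)C)C(=O)C=C2O[C@@]3(C)C[C@@]12C[C@H]4[C@H]3CC[C@@]4(C)O | intermediate
11 | hydroxy triketone: the target lacking both prenyl groups (C3H2), 7'-OH free | CC(C)C(=O)C1=C(O)CC(=O)[C@]2(C[C@H]3[C@@H](CC[C@@]3(C)O)[C@@](C)(O)C2)C1=O | intermediate
12 | mono-prenyl triketone: the target lacking one prenyl group at C3, drawn as the C2/C4 dienol | CC(C)=CCC1=C(O)[C@]2(C[C@H]3[C@@H](CC[C@@]3(C)O)[C@@](C)(O)C2)C(=O)C(C(=O)C(C)C)=C1O | intermediate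
13 | target (in these labels C1 R, C2' S, C3' R, C6' R, C7' S) | CC(C)=CCC1(CC=C(C)C)C(=O)[C@]2(C[C@H]3[C@@H](CC[C@@]3(C)O)[C@@](C)(O)C2)C(=O)C(C(=O)C(C)C)=C1O | target

**Step count**
Total: 6 steps. Longest linear sequence: 6 steps (1 to 13); phloroglucinol enters at step 2.

**Steps most likely to fail**

Step 3 is the weakest. Ring opening of the aromatic chromene costs the phloroglucinol aromaticity. The diene terminus C1 is fully substituted and carries an inside carbonyl, and the dienophile is unactivated. The cycloaddition may therefore be too slow below decomposition temperatures, and the cis/trans and OH/CH3 facial selectivities are likely modest. Fallback: set out from 3 and condense it with cyclohexane-1,3-dione in place of phloroglucinol (ethylenediammonium diacetate, MeOH, 65 °C). The Knoevenagel product is the alkylidene dione F1, which rests as the non-aromatic 2H-pyran F2. Its ring opens without any loss of aromaticity, so heating (PhMe, 180 °C) should give the spiro dione F3 more readily. IBX (DMSO, 70 °C) dehydrogenates ring A to the spiro enedione F4 (either side, both converge). Wacker-type oxidation of the enone β-carbon (Na2PdCl4 cat., tBuOOH, AcOH/H2O, 50 °C) adds the third ring oxygen and comes back at 7.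

Step 4: hydrogen-atom transfer to the hindered C8' next to the quaternary carbon may be slow, and the ring A enone may be reduced instead. Fallback: set out from 7 with an iodoetherification. NIS (3.3 equiv, NaHCO3, CH2Cl2, 0 °C) first iodinates the two enolic ring A carbons. It then activates C7'=C8' from the face opposite the axial enol oxygen, and trans-diaxial addition gives the triiodo bridged enol ether F5. Bu3SnH/AIBN (PhH, 80 °C) removes all three iodines and comes back at 8, whichever ring A oxygen was differentiated by the ring iodines.

Step 6: the vinylogous ester sits in an anionic triketone and may open slowly. Warm alkali can deacylate the triketone, and O-prenylation or mono-alkylation will lower the yield. Fallback: set out from 10, open the bridge with LiOH (THF/H2O, rt) and isolate hydroxy triketone 11 after cold acidification. Neutral Tsuji–Trost prenylation (Pd(PPh3)4, zerovalent palladium, 5 mol %, methyl 2-methylbut-3-en-2-yl carbonate, THF, rt) then gives mono-prenyl triketone 12, this time isolated. A second round of the same alkylation comes back at 13.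

**Further compounds**
F1 | step 3 | 2-[(2E,6R)-6-hydroxy-2,6-dimethylocta-2,7-dienylidene]cyclohexane-1,3-dione | C=C[C@](C)(O)CC/C=C(\C)C=C1C(=O)CCCC1=O
F2 | step 3 | 2-[(3R)-3-hydroxy-3-methylpent-4-enyl]-3-methyl-2,6,7,8-tetrahydro-5H-chromen-5-one (both C2 epimers) | C=C[C@](C)(O)CCC1OC2=C(C=C1C)C(=O)CCC2
F3 | step 3 | spiro dione (analogue of 7 with cyclohexane-1,3-dione as ring A) | O=C1CCCC(=O)C12C[C@H]3[C@@H](CC[C@@]3(C)O)C(C)=C2
F4 | step 3 | spiro cyclohex-4-ene-1,3-dione from F3 (both spiro epimers) | O=C1C=CCC(=O)C12C[C@H]3[C@@H](CC[C@@]3(C)O)C(C)=C2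
F5 | step 4 | 3,5,8'-triiodo bridged enol ether (8'-iodine trans to the bridging oxygen) | OC1=C(I)C(=O)C(I)=C2O[C@@]3(C)[C@H](I)[C@@]12C[C@H]4[C@H]3CC[C@@]4(C)O
F0 | step 6 | none | none
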